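**Plan**

1. Cuts (benzofuran numbering): O1–C7a together with C7–C(=O) in one operation, then C3–C3a, then the CH2–CH2 and ArCH2–CH bonds of the C5 side chain; O6 is carried as a methyl ether until the end.
2. Enabling feature: in ring A (the benzene ring) the oxygen-bearing C7a is bonded directly to the aroyl-bearing C7, and the C2 carbinol oxygen sits two carbons from C3a. A 3-methoxyaryne across C7/C7a therefore takes that oxygen at C7a, closing ring C (the dihydrofuran), and leaves a carbanion at C7 for acylation with ring B (the 3-hydroxyphenyl ring).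
3. Forward order: 2,6-dimethoxytoluene is dibrominated symmetrically; the side chain is built on the benzylic carbon; one bromine becomes the C3/C2 carbinol arm and the other the aryne trigger; ring C closes with attachment of ring B in the same flask; two deprotections finish.
4. Stereochemistry: the side-chain (R) center comes from an Evans dienolate alkylation with (4R)-4-benzyl-1,3-oxazolidin-2-one; the (S) center at C2 comes from a hydrolytic kinetic resolution of the epoxide and is carried through with retention.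
5. The mirror symmetry of the 2-alkyl-1,3-dimethoxybenzene core removes all regiochemical questions on ring A; the ketone later singles out O6 for demethylation by chelation.

Key step: step 14

Remark: target atoms are numbered as in 2,3-dihydro-1-benzofuran (O1, C2, C3, C3a, C4 to C7, C7a). The (R,R) resolution catalyst is assumed to leave the (S)-epoxide, as for other terminal epoxides whose substituent outranks the ring CH2 in the sequence rules.

**Route**

Step 1
Reactants: 1 2,6-dimethoxytoluene
Product: 2 1,5-dibromo-2,4-dimethoxy-3-methylbenzene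
Conditions: Br2 (2.1 equiv), CH2Cl2, 0 °C to rt
Reagents that add atoms: bromine, BrBr
Why: Electrophilic aromatic bromination should go twice, to the two equivalent positions that are ortho to one methoxy group and para to the other, leaving the position meta to both untouched.

Step 2
Reactants: 2 1,5-dibromo-2,4-dimethoxy-3-methylbenzene
Product: 3 1,5-dibromo-3-(bromomethyl)-2,4-dimethoxybenzene
Conditions: NBS (1.05 equiv), AIBN (cat.), PhCF3, 80 °C
Reagents that add atoms: N-bromosuccinimide, O=C1CCC(=O)N1Br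
Why: Wohl–Ziegler radical bromination should take the only benzylic C–H bonds, since both activated ring positions already carry bromine.

Step 3
Reactants: 4 (4R)-4-benzyl-1,3-oxazolidin-2-one; 5 3-methylbut-2-enoyl chloride
Product: 7 (4R)-4-benzyl-3-(3-methylbut-2-enoyl)-1,3-oxazolidin-2-one, via lithium oxazolidinide 6 (not isolated)
Conditions: n-BuLi (1.0 equiv), THF, −78 °C; then 5, −78 to 0 °C
Reagents that add atoms: none
Why: N-Acylation of the lithiated auxiliary by an acid chloride is the standard preparation of Evans imides.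

Step 4
Reactants: 7 (4R)-4-benzyl-3-(3-methylbut-2-enoyl)-1,3-oxazolidin-2-one; 3 1,5-dibromo-3-(bromomethyl)-2,4-dimethoxybenzene
Product: 9 (4R)-4-benzyl-3-[(2R)-2-[(3,5-dibromo-2,6-dimethoxyphenyl)methyl]-3-methylbut-3-enoyl]-1,3-oxazolidin-2-one, via sodium dienolate 8 (not isolated)
Conditions: NaN(SiMe3)2 (1.1 equiv), THF, −78 °C; then 3, −78 to −30 °C
Reagents that add atoms: none
Why: γ-Deprotonation gives the chelated (Z)-dienolate, which should be benzylated at the α-carbon (deconjugative Evans alkylation) on the face opposite the C4 benzyl group of the auxiliary, setting the α-isopropenyl center as (R).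

Step 5
Reactants: 9 (4R)-4-benzyl-3-[(2R)-2-[(3,5-dibromo-2,6-dimethoxyphenyl)methyl]-3-methylbut-3-enoyl]-1,3-oxazolidin-2-one
Product: 10 (2R)-2-[(3,5-dibromo-2,6-dimethoxyphenyl)methyl]-3-methylbut-3-en-1-ol
Conditions: LiBH4 (2 equiv), H2O (1 equiv), Et2O, 0 °C
Reagents that add atoms: none
Why: Reductive cleavage of the N-acyloxazolidinone by LiBH4 should give the primary alcohol and the recoverable auxiliary without touching the α-center, the aryl bromides or the alkene.

Step 6
Reactants: 10 (2R)-2-[(3,5-dibromo-2,6-dimethoxyphenyl)methyl]-3-methylbut-3-en-1-ol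
Product: 11 1,5-dibromo-3-[(2R)-2-(iodomethyl)-3-methylbut-3-en-1-yl]-2,4-dimethoxybenzene
Conditions: PPh3, I2, imidazole, CH2Cl2, 0 °C to rt
Reagents that add atoms: iodine, I-I
Why: The Appel reaction converts the primary alcohol into the iodide under neutral conditions with no change at the adjacent center.

Step 7
Reactants: 11 1,5-dibromo-3-[(2R)-2-(iodomethyl)-3-methylbut-3-en-1-yl]-2,4-dimethoxybenzene; 12 2-methylallylmagnesium chloride
Product: 13 1,5-dibromo-2,4-dimethoxy-3-[(2R)-5-methyl-2-(prop-1-en-2-yl)hex-5-en-1-yl]benzene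
Conditions: 12 (2 equiv), CuI (10 mol %), THF, −30 to 0 °C
Reagents that add atoms: none
Why: Copper-catalysed cross-coupling of an allylic Grignard reagent with a primary alkyl iodide should join the two sp3 carbons; both ends of the symmetrical methallyl unit give the same product and the aryl bromides are inert under these conditions.

Step 8
Reactants: 14 2-methylbut-3-en-2-ol
Product: 15 3-(methoxymethoxy)-3-methylbut-1-ene
Conditions: MOMCl (2 equiv), i-Pr2NEt (3 equiv), NaI (cat.), CH2Cl2, 0 to 40 °C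
Reagents that add atoms: chloromethyl methyl ether, COCCl
Why: O-Alkylation of the tertiary alcohol (MOM protection) gives an ether that cannot migrate to a neighbouring alkoxide and is stable to organolithium reagents.

Step 9
Reactants: 15 3-(methoxymethoxy)-3-methylbut-1-ene
Product: 16 rac-2-[2-(methoxymethoxy)propan-2-yl]oxirane
Conditions: mCPBA, NaHCO3, CH2Cl2, rt
Reagents that add atoms: 3-chloroperbenzoic acid, O=C(OO)c1cccc(Cl)c1
Why: Prilezhaev epoxidation of the terminal alkene.

Step 10
Reactants: 16 rac-2-[2-(methoxymethoxy)propan-2-yl]oxirane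
Product: 17 (2S)-2-[2-(methoxymethoxy)propan-2-yl]oxirane
Conditions: (R,R)-(salen)Co(OAc) (1 mol %; trivalent cobalt; salen = N,N'-bis(3,5-di-tert-butylsalicylidene)cyclohexane-1,2-diamine dianion), H2O (0.55 equiv), THF, 0 °C to rt; distillation
Reagents that add atoms: none
Why: The Jacobsen hydrolytic kinetic resolution should hydrolyse the (R)-epoxide to its diol and leave the (S)-epoxide, the sense expected for the (R,R) catalyst with a terminal epoxide of this substitution type.

Step 11
Reactants: 13 1,5-dibromo-2,4-dimethoxy-3-[(2R)-5-methyl-2-(prop-1-en-2-yl)hex-5-en-1-yl]benzene; 17 (2S)-2-[2-(methoxymethoxy)propan-2-yl]oxirane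
Product: 19 (2S)-1-{5-bromo-2,4-dimethoxy-3-[(2R)-5-methyl-2-(prop-1-en-2-yl)hex-5-en-1-yl]phenyl}-3-(methoxymethoxy)-3-methylbutan-2-ol, via aryllithium 18 (not isolated)
Conditions: n-BuLi (1.0 equiv), THF, −78 °C; then BF3·OEt2 (1.2 equiv) and 17 (1.2 equiv), −78 °C
Reagents that add atoms: none
Why: Bromine–lithium exchange of one of the two equivalent aryl bromides followed by BF3-promoted epoxide opening at the terminal carbon should give the secondary alcohol with its C–O center untouched, hence (S).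

Step 12
Reactants: 20 methyl 3-hydroxybenzoate
Product: 21 methyl 3-(methoxymethoxy)benzoate
Conditions: MOMCl, i-Pr2NEt, CH2Cl2, 0 °C to rt
Reagents that add atoms: chloromethyl methyl ether, COCCl
Why: Phenol O-alkylation (MOM protection) masks the acidic OH of ring B for the organolithium step.

Step 13
Reactants: 21 methyl 3-(methoxymethoxy)benzoate
Product: 22 N-methoxy-3-(methoxymethoxy)-N-methylbenzamide
Conditions: MeNHOMe·HCl (1.5 equiv), i-PrMgCl (3 equiv), THF, −20 °C
Reagents that add atoms: N,O-dimethylhydroxylamine hydrochloride, CNOC.Cl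
Why: Aminolysis of the methyl ester by the magnesium amide of N,O-dimethylhydroxylamine is a standard route to Weinreb amides.

Step 14
Reactants: 19 (2S)-1-{5-bromo-2,4-dimethoxy-3-[(2R)-5-methyl-2-(prop-1-en-2-yl)hex-5-en-1-yl]phenyl}-3-(methoxymethoxy)-3-methylbutan-2-ol; 22 N-methoxy-3-(methoxymethoxy)-N-methylbenzamide
Product: 26 [(2S)-4,6-dimethoxy-2-[2-(methoxymethoxy)propan-2-yl]-5-[(2R)-5-methyl-2-(prop-1-en-2-yl)hex-5-en-1-yl]-2,3-dihydro-1-benzofuran-7-yl][3-(methoxymethoxy)phenyl]methanone, via aryne lithium alkoxide 23 (not isolated), via cyclised aryllithium 24 (not isolated), via tetrahedral lithium adduct 25 (not isolated)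
Conditions: lithium 2,2,6,6-tetramethylpiperidide (LiTMP, 2.2 equiv), THF, −78 to −30 °C; then 22 (1.3 equiv), −78 to 0 °C; aqueous quench
Reagents that add atoms: none
Why: LiTMP forms the lithium alkoxide of 19 and then removes the single ring hydrogen, which lies ortho to bromine, so that loss of LiBr gives the 3-methoxyaryne 23; its tethered alkoxide adds to the nearer aryne carbon to give aryllithium 24, flanked by two oxygen substituents, which adds to Weinreb amide 22 to form the chelated adduct 25 that collapses to ketone 26 only on work-up. The closest known reaction type is the anionic aryne cyclisation of a tethered heteroatom nucleophile with electrophilic quench of the cyclised aryllithium, combined with the Weinreb ketone synthesis. Ring C closes in a 5-exo-dig mode by in-plane attack of oxygen on the aryne carbon that becomes C7a. No stereocenter is created: C2 keeps the (S) configuration set in 17 because its C–O bond is not broken, and the remote (R) center is untouched. The step needs C–O bond formation at C7a only, use of the secondary and not the tertiary oxygen, and mono-acylation: the two-atom tether reaches only the aryne carbon distal to the methoxy group (also the electronically preferred site of a 3-methoxyaryne, which places the carbanion next to that methoxy group), the tertiary oxygen is blocked as a MOM ether, and the N-methoxy-N-methylamide cannot add twice.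

Step 15
Reactants: 26 [(2S)-4,6-dimethoxy-2-[2-(methoxymethoxy)propan-2-yl]-5-[(2R)-5-methyl-2-(prop-1-en-2-yl)hex-5-en-1-yl]-2,3-dihydro-1-benzofuran-7-yl][3-(methoxymethoxy)phenyl]methanone
Product: 27 [(2S)-2-(2-hydroxypropan-2-yl)-4,6-dimethoxy-5-[(2R)-5-methyl-2-(prop-1-en-2-yl)hex-5-en-1-yl]-2,3-dihydro-1-benzofuran-7-yl](3-hydroxyphenyl)methanone
Conditions: ZnBr2 (3 equiv), n-PrSH (6 equiv), CH2Cl2, 0 °C to rt
Reagents that add atoms: none
Why: Lewis-acid-assisted transfer of both methoxymethyl groups to the thiol (acetal exchange) should free the ring B phenol and the tertiary alcohol while O6 is still methylated, so that no free phenol sits next to the isopropenyl group during the Lewis-acidic step.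

Step 16
Reactants: 27 [(2S)-2-(2-hydroxypropan-2-yl)-4,6-dimethoxy-5-[(2R)-5-methyl-2-(prop-1-en-2-yl)hex-5-en-1-yl]-2,3-dihydro-1-benzofuran-7-yl](3-hydroxyphenyl)methanone
Product: 28 [(2S)-6-hydroxy-2-(2-hydroxypropan-2-yl)-4-methoxy-5-[(2R)-5-methyl-2-(prop-1-en-2-yl)hex-5-en-1-yl]-2,3-dihydro-1-benzofuran-7-yl](3-hydroxyphenyl)methanone
Conditions: MgI2·OEt2 (4 equiv), toluene, 80 °C; aqueous quench
Reagents that add atoms: none
Why: Chelation-controlled demethylation: magnesium held between the ketone oxygen and the ortho methoxy oxygen (O6) should activate only that methyl group for SN2 attack by iodide, whereas the para methoxy group (O4) is not chelated and the hindered secondary C2–O1 bond resists iodide.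

**Compound list**

1 | 2,6-dimethoxytoluene | Cc1c(OC)cccc1OC | starting material
2 | 1,5-dibromo-2,4-dimethoxy-3-methylbenzene | Cc1c(OC)c(Br)cc(Br)c1OC | intermediate
3 | 1,5-dibromo-3-(bromomethyl)-2,4-dimethoxybenzene | BrCc1c(OC)c(Br)cc(Br)c1OC | intermediate
4 | (4R)-4-benzyl-1,3-oxazolidin-2-one | O=C1N[C@H](Cc2ccccc2)CO1 | starting material
5 | 3-methylbut-2-enoyl chloride | CC(C)=CC(Cl)=O | starting material
6 | N-lithio-(4R)-4-benzyl-1,3-oxazolidin-2-one | [Li]N1[C@H](Cc2ccccc2)COC1=O | intermediate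
7 | (4R)-4-benzyl-3-(3-methylbut-2-enoyl)-1,3-oxazolidin-2-one | CC(C)=CC(=O)N1[C@H](Cc2ccccc2)COC1=O | intermediate
8 | sodium (Z)-dienolate of 7 | C=C(C)/C=C(\O[Na])N1[C@H](Cc2ccccc2)COC1=O | intermediate
9 | (4R)-4-benzyl-3-[(2R)-2-[(3,5-dibromo-2,6-dimethoxyphenyl)methyl]-3-methylbut-3-enoyl]-1,3-oxazolidin-2-one | O=C([C@H](Cc1c(OC)c(Br)cc(Br)c1OC)C(=C)C)N1[C@H](Cc2ccccc2)COC1=O | intermediate
10 | (2R)-2-[(3,5-dibromo-2,6-dimethoxyphenyl)methyl]-3-methylbut-3-en-1-ol | OC[C@H](Cc1c(OC)c(Br)cc(Br)c1OC)C(=C)C | intermediate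
11 | 1,5-dibromo-3-[(2R)-2-(iodomethyl)-3-methylbut-3-en-1-yl]-2,4-dimethoxybenzene | IC[C@H](Cc1c(OC)c(Br)cc(Br)c1OC)C(=C)C | intermediate
12 | 2-methylallylmagnesium chloride | C=C(C)C[Mg]Cl | starting material
13 | 1,5-dibromo-2,4-dimethoxy-3-[(2R)-5-methyl-2-(prop-1-en-2-yl)hex-5-en-1-yl]benzene | C=C(C)CC[C@H](Cc1c(OC)c(Br)cc(Br)c1OC)C(=C)C | intermediate
14 | 2-methylbut-3-en-2-ol | C=CC(C)(C)O | starting material
15 | 3-(methoxymethoxy)-3-methylbut-1-ene | C=CC(C)(C)OCOC | intermediate
16 | rac-2-[2-(methoxymethoxy)propan-2-yl]oxirane | COCOC(C)(C)C1CO1 | intermediate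
17 | (2S)-2-[2-(methoxymethoxy)propan-2-yl]oxirane | COCOC(C)(C)[C@@H]1CO1 | intermediate
18 | {5-bromo-2,4-dimethoxy-3-[(2R)-5-methyl-2-(prop-1-en-2-yl)hex-5-en-1-yl]phenyl}lithium | C=C(C)CC[C@H](Cc1c(OC)c(Br)cc([Li])c1OC)C(=C)C | intermediate
19 | (2S)-1-{5-bromo-2,4-dimethoxy-3-[(2R)-5-methyl-2-(prop-1-en-2-yl)hex-5-en-1-yl]phenyl}-3-(methoxymethoxy)-3-methylbutan-2-ol | C=C(C)CC[C@H](Cc1c(OC)c(Br)cc(C[C@@H](C(C)(C)OCOC)O)c1OC)C(=C)C | intermediate
20 | methyl 3-hydroxybenzoate | COC(=O)c1cccc(O)c1 | starting material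
21 | methyl 3-(methoxymethoxy)benzoate | COCOc1cccc(C(=O)OC)c1 | intermediate
22 | N-methoxy-3-(methoxymethoxy)-N-methylbenzamide | COCOc1cccc(C(=O)N(C)OC)c1 | intermediate
23 | lithium alkoxide of the 3-methoxyaryne derived from 19 | C=C(C)CC[C@H](CC1=C(OC)C#CC(C[C@@H](C(C)(C)OCOC)O[Li])=C1OC)C(=C)C | intermediate
24 | {(2S)-4,6-dimethoxy-2-[2-(methoxymethoxy)propan-2-yl]-5-[(2R)-5-methyl-2-(prop-1-en-2-yl)hex-5-en-1-yl]-2,3-dihydro-1-benzofuran-7-yl}lithium | C=C(C)CC[C@H](Cc1c(OC)c([Li])c2c(c1OC)C[C@@H](C(C)(C)OCOC)O2)C(=C)C | intermediate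
25 | lithium alkoxide adduct of 24 with 22 (tetrahedral intermediate) | C=C(C)CC[C@H](Cc1c(OC)c(C(O[Li])(N(C)OC)c2cccc(OCOC)c2)c2c(c1OC)C[C@@H](C(C)(C)OCOC)O2)C(=C)C | intermediate
26 | [(2S)-4,6-dimethoxy-2-[2-(methoxymethoxy)propan-2-yl]-5-[(2R)-5-methyl-2-(prop-1-en-2-yl)hex-5-en-1-yl]-2,3-dihydro-1-benzofuran-7-yl][3-(methoxymethoxy)phenyl]methanone | C=C(C)CC[C@H](Cc1c(OC)c(C(=O)c2cccc(OCOC)c2)c2c(c1OC)C[C@@H](C(C)(C)OCOC)O2)C(=C)C | intermediate
27 | [(2S)-2-(2-hydroxypropan-2-yl)-4,6-dimethoxy-5-[(2R)-5-methyl-2-(prop-1-en-2-yl)hex-5-en-1-yl]-2,3-dihydro-1-benzofuran-7-yl](3-hydroxyphenyl)methanone | C=C(C)CC[C@H](Cc1c(OC)c(C(=O)c2cccc(O)c2)c2c(c1OC)C[C@@H](C(C)(C)O)O2)C(=C)C | intermediate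
28 | [(2S)-6-hydroxy-2-(2-hydroxypropan-2-yl)-4-methoxy-5-[(2R)-5-methyl-2-(prop-1-en-2-yl)hex-5-en-1-yl]-2,3-dihydro-1-benzofuran-7-yl](3-hydroxyphenyl)methanone | C=C(C)CC[C@H](Cc1c(O)c(C(=O)c2cccc(O)c2)c2c(c1OC)C[C@@H](C(C)(C)O)O2)C(=C)C | target

**Step count**

Total: 16 steps. Longest linear sequence: 10 steps (1, 2, 4, 5, 6, 7, 11, 14, 15, 16).

**Steps most likely to fail**

Step 14. The cyclised aryllithium may be lost by proton transfer before it is acylated, or the Weinreb amide may be degraded by residual amide base, so that ring closure and acylation do not couple in one flask. The fallback separates the two events and sets out from 19. Treatment with LiTMP alone (THF, −78 to 0 °C) and an aqueous quench should give (2S)-4,6-dimethoxy-2-[2-(methoxymethoxy)propan-2-yl]-5-[(2R)-5-methyl-2-(prop-1-en-2-yl)hex-5-en-1-yl]-2,3-dihydro-1-benzofuran F1. Directed ortho-lithiation of F1 at C7, the only ring C–H, which lies between O1 and the C6 methoxy group (n-BuLi, THF, 0 °C), and addition to 22 then comes back to the route at 26.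

Step 4. The dienolate may be alkylated at the γ-carbon, with poor facial control, or only slowly by the doubly ortho-substituted benzylic bromide. The fallback sets the center by a standard Evans enolate benzylation and sets out from 3. (4S)-4-Benzyl-3-(5-methylhex-5-enoyl)-1,3-oxazolidin-2-one F2 is prepared from (4S)-4-benzyl-1,3-oxazolidin-2-one and 5-methylhex-5-enoyl chloride. Its sodium enolate (NaN(SiMe3)2, THF, −78 °C) is alkylated with 3 to give (4S)-4-benzyl-3-[(2R)-2-[(3,5-dibromo-2,6-dimethoxyphenyl)methyl]-5-methylhex-5-enoyl]-1,3-oxazolidin-2-one F3. Me2AlN(OMe)Me converts it into (2R)-2-[(3,5-dibromo-2,6-dimethoxyphenyl)methyl]-N-methoxy-N,5-dimethylhex-5-enamide F4, and MeMgBr gives (3R)-3-[(3,5-dibromo-2,6-dimethoxyphenyl)methyl]-6-methylhept-6-en-2-one F5. Wittig methylenation (Ph3P=CH2, THF, 0 °C) comes back to the route at 13.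

Step 16. The two aryl methyl ethers may not be discriminated, or the freed O6 phenol may add to the neighbouring isopropenyl group under Lewis acid. The fallback inverts the logic and sets out from 26. Both aryl methyl ethers are cleaved by sodium ethanethiolate (NaSEt, DMF, 100 °C) to give [(2S)-4,6-dihydroxy-2-[2-(methoxymethoxy)propan-2-yl]-5-[(2R)-5-methyl-2-(prop-1-en-2-yl)hex-5-en-1-yl]-2,3-dihydro-1-benzofuran-7-yl][3-(methoxymethoxy)phenyl]methanone F6. The O4 phenol, which is not hydrogen-bonded to the ketone, is then methylated selectively (MeI 1.0 equiv, K2CO3, acetone, rt) to give [(2S)-6-hydroxy-4-methoxy-2-[2-(methoxymethoxy)propan-2-yl]-5-[(2R)-5-methyl-2-(prop-1-en-2-yl)hex-5-en-1-yl]-2,3-dihydro-1-benzofuran-7-yl][3-(methoxymethoxy)phenyl]methanone F7. Removal of the two MOM groups (ZnBr2, n-PrSH, CH2Cl2, 0 °C) comes back to the route at 28.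

**Further compounds**

F1 | step 14 | (2S)-4,6-dimethoxy-2-[2-(methoxymethoxy)propan-2-yl]-5-[(2R)-5-methyl-2-(prop-1-en-2-yl)hex-5-en-1-yl]-2,3-dihydro-1-benzofuran | C=C(C)CC[C@H](Cc1c(OC)cc2c(c1OC)C[C@@H](C(C)(C)OCOC)O2)C(=C)C
F2 | step 4 | (4S)-4-benzyl-3-(5-methylhex-5-enoyl)-1,3-oxazolidin-2-one | C=C(C)CCCC(=O)N1[C@@H](Cc2ccccc2)COC1=O
F3 | step 4 | (4S)-4-benzyl-3-[(2R)-2-[(3,5-dibromo-2,6-dimethoxyphenyl)methyl]-5-methylhex-5-enoyl]-1,3-oxazolidin-2-one | C=C(C)CC[C@H](Cc1c(OC)c(Br)cc(Br)c1OC)C(=O)N1[C@@H](Cc2ccccc2)COC1=O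
F4 | step 4 | (2R)-2-[(3,5-dibromo-2,6-dimethoxyphenyl)methyl]-N-methoxy-N,5-dimethylhex-5-enamide | C=C(C)CC[C@H](Cc1c(OC)c(Br)cc(Br)c1OC)C(=O)N(C)OC
F5 | step 4 | (3R)-3-[(3,5-dibromo-2,6-dimethoxyphenyl)methyl]-6-methylhept-6-en-2-one | C=C(C)CC[C@H](Cc1c(OC)c(Br)cc(Br)c1OC)C(C)=O
F6 | step 16 | [(2S)-4,6-dihydroxy-2-[2-(methoxymethoxy)propan-2-yl]-5-[(2R)-5-methyl-2-(prop-1-en-2-yl)hex-5-en-1-yl]-2,3-dihydro-1-benzofuran-7-yl][3-(methoxymethoxy)phenyl]methanone | C=C(C)CC[C@H](Cc1c(O)c(C(=O)c2cccc(OCOC)c2)c2c(c1O)C[C@@H](C(C)(C)OCOC)O2)C(=C)C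
F7 | step 16 | [(2S)-6-hydroxy-4-methoxy-2-[2-(methoxymethoxy)propan-2-yl]-5-[(2R)-5-methyl-2-(prop-1-en-2-yl)hex-5-en-1-yl]-2,3-dihydro-1-benzofuran-7-yl][3-(methoxymethoxy)phenyl]methanone | C=C(C)CC[C@H](Cc1c(O)c(C(=O)c2cccc(OCOC)c2)c2c(c1OC)C[C@@H](C(C)(C)OCOC)O2)C(=C)C
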